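(The numbers in the tables were generated by integration for an exercise.)

I had to say what stood in the flask at 20 min, from runs read no later than 15.0 min.

| setting | winter | midnight | dawn | flask |
|---|---|---|---|---|
| Q | 0.067 M | 0.15 M | 0.10 M | 0.10 M |
| Z | 0.20 M | 0.20 M | 0.10 M | 0.200 M |
| remark | run made earlier | run made earlier | run made earlier |  |
| time |  |  |  | 20 min |

| run | time / min | G / % | E / % | Q / % |
|---|---|---|---|---|
| winter | 2.50 | 6.9 | 56.1 | 0 |
| winter | 5.00 | 6.6 | 44.6 | 0 |
| winter | 8.00 | 8.1 | 38.5 | 0 |
| winter | 10.0 | 7.6 | 35.3 | 0 |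
| winter | 12.0 | 8.6 | 34.4 | 0.4 |
| winter | 15.0 | 9.4 | 31.6 | 0.7 |
| midnight | 2.50 | 3.2 | 34.1 | 43.8 |
| midnight | 5.00 | 3.2 | 35.9 | 34.1 |
| midnight | 8.00 | 3.7 | 35.8 | 29.1 |
| midnight | 10.0 | 3.4 | 36.3 | 26.3 |
| midnight | 12.0 | 3.1 | 35.0 | 25.1 |
| midnight | 15.0 | 4.1 | 36.6 | 23.8 |
| dawn | 1.33 | 2.0 | 50.3 | 36.3 |
| dawn | 4.00 | 3.2 | 53.1 | 18.8 |
| dawn | 8.00 | 4.5 | 52.5 | 9.8 |
| dawn | 12.0 | 4.2 | 54.5 | 5.1 |
| dawn | 15.0 | 5.5 | 54.1 | 4.4 |

(standard deviation of a reading: 0.5 percentage points)

1. how much G there is at 20 min, in percent of the Q charged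
2. concentration of E in solution at 20 min, in percent of saturation

- as a solid, counted per litre of solution: Q
- the earlier runs were read with a standard deviation of 0.5 percentage points
- at the start none of Q is in solution
- E is what Q becomes in solution
- E means what is dissolved; the solid is not counted in it

The run nearest in look was dawn, with the flask's charge of Q and half its Z. Dawn's E stood at 54.1% of the charge with 4.4% still solid, and I read that as saturation for this charge. The part that had left Q and E crept from 37.7% to 41.5% between 8.00 min and 15.0 min, although E stayed high, so I suspected Z, not E, of holding dawn back.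

In dawn, G stayed near a steady part of what had left, within the scatter. I supposed G to stand in a fast equilibrium with an unseen form; forward and back rates then cancel time from the ratio, so I reckoned G divided by everything gone from Q and E, over dawn's last three readings: 11.9%, the G share, a reading with its scatter.

The flask has winter's and midnight's Z. Counted on the flask's charge, those runs had lost 45.4% and 59.4% by 15.0 min, both more than dawn. As my own estimate for the flask I took the middle, 52.4%, and added nothing for the later minutes. With the solid assumed gone, that estimate puts 47.6% in E, less than the saturation read from dawn, which is 88.0% of it, with G at 6.24%.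

The forecast differed a little, at 6.4% (5.4% to 7.6%) and 82% (72% to 92%), and it said: “Flask: solid should be gone.”

The flask gave 6.40% of G, with E at 83.0% of saturation.

    E + Z → G (k = 0.0620 M⁻¹ s⁻¹)
    2 Z → D (k = 0.0510 M⁻¹ s⁻¹)
    G ⇌ J (K = 7.40, k = 0.0740 s⁻¹)
    Q + G → X (k = 0.0300 M⁻¹ s⁻¹)
    Q ⇌ E, rate k5*(cs5 - [E]) while solid is left; crystals form when [E] > cs5 (solubility = 0.0540 M, k = 0.0580 s⁻¹)

By then Z was down to 0.37% of its charge. With E at 44.8%, the G share gives 6.57% of G in this flask. In the neighbouring flask with 0.060 M of Q, E stood at 27.1%, so the share gives 8.68%, and that flask held 8.72%.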